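The route rests on taking the carboxyl carbon C1' of the side chain out as carbon monoxide. C1' and the phenol oxygen O5 are joined through C2', C3', C6 and C5, so these six atoms are a latent 4-pentyl-3,4-dihydrocoumarin ring on the arene. One palladium hydride cyclocarbonylation of 2-(hept-1-en-2-yl)-3,5-dimethoxyphenol, a 1,1-disubstituted styrene with an ortho phenol, should form the C2'–C1' and C1'–O5 bonds, close that lactone and set the benzylic centre C3' (R). The lactone then masks O5 and the acid while the cis-2,3-dimethylchromanone ring and the C8 prenyl group are added.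

Key step: step 4

Assumption: quinidine is taken as the alkaloid that leads to the (2S,3R) cis-chromanone; should the sense prove opposite, quinine is used and nothing else changes. The route is written for the DIOP antipode that leads to the 4R lactone.

Numbering: the target uses chroman-4-one numbering (O1, C2–C4, C4a, C5–C8, C8a) with the side chain primed from the carboxyl carbon C1' to the benzylic carbon C3'. Lactones 9–12 use chroman-2-one numbering, in which C8, C7, C6 and C5 are the future C4a, C8a, C8 and C7. Tricycles 13–16 use pyrano[2,3-f]chromene numbering, in which C6 is the future C8.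

Step 1
Reactants: 1 1,3,5-trimethoxybenzene; 2 hexanoyl chloride
Product: 4 1-(2-hydroxy-4,6-dimethoxyphenyl)hexan-1-one, via trimethoxyphenyl ketone 3 (not isolated)
Conditions: AlCl3 (2.5 equiv), CH2Cl2, 0 °C → 40 °C; aq. HCl
Reagents that add atoms: none
Why: Friedel–Crafts acylation of the threefold-symmetric arene can give only one ketone, and the excess AlCl3, chelated between the carbonyl and one of the two equivalent ortho methoxy oxygens, should then remove that one methyl group as chloromethane (Lewis acid ortho-demethylation), after which the aluminium phenoxide chelate shields the second ortho ether.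

Step 2
Reactants: 4 1-(2-hydroxy-4,6-dimethoxyphenyl)hexan-1-one
Product: 5 1-(2-{[tert-butyl(dimethyl)silyl]oxy}-4,6-dimethoxyphenyl)hexan-1-one
Conditions: TBSCl, imidazole, DMF, rt → 40 °C
Reagents that add atoms: tert-butyldimethylsilyl chloride, CC(C)(C)[Si](C)(C)Cl
Why: Routine phenol silylation masks the acidic OH, which would otherwise protonate the titanium methylidene of the next step and leave the ketone as an unreactive chelated phenoxide.

Step 3
Reactants: 5 1-(2-{[tert-butyl(dimethyl)silyl]oxy}-4,6-dimethoxyphenyl)hexan-1-one
Product: 7 2-(hept-1-en-2-yl)-3,5-dimethoxyphenol, via silylated alkene 6 (not isolated)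
Conditions: Cp2TiMe2, toluene, 70 °C, dark; filtration through basic alumina; then TBAF, AcOH, THF, 0 °C
Reagents that add atoms: dimethyltitanocene Cp2TiMe2, C[Ti+2]C.c1cc[cH-]c1.c1cc[cH-]c1
Why: Petasis methylenation (Cp2Ti=CH2 formed by loss of methane, then oxatitanacyclobutane cycloreversion) converts hindered, enolisable aryl ketones into 1,1-disubstituted alkenes without acid or base, so the double bond cannot move into the chain, and acetic acid-buffered fluoride then frees the phenol without the acidity that would isomerise or dimerise this electron-rich styrene.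

Step 4
Reactants: 7 2-(hept-1-en-2-yl)-3,5-dimethoxyphenol; 8 carbon monoxide
Product: 9 (4R)-5,7-dimethoxy-4-pentylchroman-2-one
Conditions: Pd(OAc)2 (5 mol %), DIOP (10 mol %, enantiomer chosen for (4R)-9), CO (35 bar), H2 (7 bar), CH2Cl2, 100 °C
Reagents that add atoms: none
Why: Pd(OAc)2, the diphosphine and CO/H2 should give a divalent palladium hydride that adds across the 1,1-disubstituted alkene with hydrogen to the aryl-bearing carbon (C3') and palladium to the CH2 terminus (C2'); CO then inserts into the Pd–C2' bond (C2'–C1' bond) and the neighbouring phenol oxygen attacks the acyl palladium (C1'–O5 bond), which releases the lactone and regenerates the hydride. The closest known reaction is the palladium-catalysed enantioselective cyclocarbonylation of 2-(1-methylvinyl)phenols to 4-methyl-3,4-dihydrocoumarins with Pd(OAc)2 and DIOP under CO/H2, applied here to a pentyl-bearing, doubly ortho-substituted member of the same substrate class. The one ring closes by 6-exo-trig attack of O5 on the acyl carbon. The new centre C3' (lactone C4, R) is created in the hydride transfer, and the alkene face is chosen by the chiral pocket of the C2-symmetric diphosphine. The step needs anti-Markovnikov hydropalladation, which the substrate secures because palladium on the fully substituted benzylic carbon, flanked by OH and OMe, would be a congested tertiary alkyl; it also needs carbonylation to outrun hydrogenation and migration of the double bond into the pentyl chain, which the high CO pressure and the phenol sitting beside the acyl group (fast intramolecular capture) should ensure.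

Step 5
Reactants: 9 (4R)-5,7-dimethoxy-4-pentylchroman-2-one; 10 tigloyl chloride [(2E)-2-methylbut-2-enoyl chloride]
Product: 11 (4R)-5,7-dimethoxy-8-[(2E)-2-methylbut-2-enoyl]-4-pentylchroman-2-one
Conditions: AlCl3, CH2Cl2, −20 → 0 °C
Reagents that add atoms: none
Why: Friedel–Crafts acylation should go to lactone C8 (the future C4a), which is para to the C5 methoxy group, ortho to the C7 methoxy group and less crowded than C6 between two methoxy groups, as is usual for 5,7-dialkoxycoumarins, while the low temperature keeps AlCl3 from demethylating or cyclising the new aryl enone.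

Step 6
Reactants: 11 (4R)-5,7-dimethoxy-8-[(2E)-2-methylbut-2-enoyl]-4-pentylchroman-2-one
Product: 12 (4R)-7-hydroxy-5-methoxy-8-[(2E)-2-methylbut-2-enoyl]-4-pentylchroman-2-one
Conditions: BCl3, CH2Cl2, −78 → −20 °C; ice-water
Reagents that add atoms: none
Why: In this chelation-controlled ether cleavage, BCl3 held between the aryl ketone and the adjacent C7 methoxy oxygen delivers chloride to that methyl group only, because the C5 methoxy group has no carbonyl neighbour and the other ortho position is the lactone oxygen, and the cold, base-free work-up keeps the freed phenol from adding to the enone.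

Step 7
Reactants: 12 (4R)-7-hydroxy-5-methoxy-8-[(2E)-2-methylbut-2-enoyl]-4-pentylchroman-2-one
Product: 13 (4R,8S,9R)-5-methoxy-8,9-dimethyl-4-pentyl-3,4,8,9-tetrahydro-2H,10H-pyrano[2,3-f]chromene-2,10-dione (cis-2,3-dimethylchromanone fused to the dihydrocoumarin)
Conditions: quinidine (20 mol %), chlorobenzene, 15 °C
Reagents that add atoms: none
Why: In this cinchona alkaloid-catalysed intramolecular oxa-Michael addition of an ortho-tigloylphenol (6-endo-trig), the quinuclidine nitrogen activates the phenol and the alkaloid hydroxyl the enone, so the oxygen should add to one face of the β-carbon (target C2, S) and the enol be protonated within the same ion pair on the face away from the new C2 methyl group, giving the kinetic cis arrangement (target C3, R); the lactone centre is remote, and any stereochemical leakage appears as diastereomers that chromatography removes.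

Step 8
Reactants: 13 (4R,8S,9R)-5-methoxy-8,9-dimethyl-4-pentyl-3,4,8,9-tetrahydro-2H,10H-pyrano[2,3-f]chromene-2,10-dione
Product: 14 (4R,8S,9R)-6-bromo-5-methoxy-8,9-dimethyl-4-pentyl-3,4,8,9-tetrahydro-2H,10H-pyrano[2,3-f]chromene-2,10-dione
Conditions: NBS, MeCN, 0 °C → rt, dark
Reagents that add atoms: N-bromosuccinimide, O=C1CCC(=O)N1Br
Why: Electrophilic aromatic bromination can only take the single remaining ring CH (tricycle C6, the future C8), which is ortho to the methoxy and ring-ether oxygens and para to the lactone oxygen, and the neutral, cold conditions leave the enolisable cis-chromanone centre untouched.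

Step 9
Reactants: 14 (4R,8S,9R)-6-bromo-5-methoxy-8,9-dimethyl-4-pentyl-3,4,8,9-tetrahydro-2H,10H-pyrano[2,3-f]chromene-2,10-dione; 15 tributyl(3-methylbut-2-enyl)stannane
Product: 16 (4R,8S,9R)-5-methoxy-8,9-dimethyl-6-(3-methylbut-2-en-1-yl)-4-pentyl-3,4,8,9-tetrahydro-2H,10H-pyrano[2,3-f]chromene-2,10-dione
Conditions: Pd(PPh3)4 (10 mol %), toluene, 100 °C
Reagents that add atoms: none
Why: Stille coupling (oxidative addition of zerovalent palladium into the C–Br bond, transfer of the allylic group from tin, reductive elimination) runs without base, so the cis centres are not exposed to enolisation, and the allylpalladium intermediate should couple through its less hindered CH2 terminus to give the linear prenyl group.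

Step 10
Reactants: 16 (4R,8S,9R)-5-methoxy-8,9-dimethyl-6-(3-methylbut-2-en-1-yl)-4-pentyl-3,4,8,9-tetrahydro-2H,10H-pyrano[2,3-f]chromene-2,10-dione
Product: 17 (3R)-3-[(2S,3R)-5-hydroxy-7-methoxy-2,3-dimethyl-8-(3-methylbut-2-en-1-yl)-4-oxo-3,4-dihydro-2H-chromen-6-yl]octanoic acid (CNP0217102.1)
Conditions: LiOH (2.2 equiv), THF/H2O, 0 °C, 15 min; then 0.5 M HCl to pH 3, 0 °C
Reagents that add atoms: lithium hydroxide, [Li+].[OH-]
Why: Saponification of the aryl ester lactone (acyl substitution with a phenoxide leaving group) should be far faster at 0 °C than hydroxide-induced enolisation of the chromanone, the liberated O5–H becomes hydrogen-bonded to the C4 carbonyl and so should not relactonise on mild acidification, and no stereocentre takes part.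

Compound list
1 | 1,3,5-trimethoxybenzene | COc1cc(OC)cc(OC)c1 | starting material
2 | hexanoyl chloride | CCCCCC(Cl)=O | starting material
3 | 1-(2,4,6-trimethoxyphenyl)hexan-1-one | CCCCCC(=O)c1c(OC)cc(OC)cc1OC | intermediate (not isolated)
4 | 1-(2-hydroxy-4,6-dimethoxyphenyl)hexan-1-one | CCCCCC(=O)c1c(O)cc(OC)cc1OC | intermediate
5 | 1-(2-{[tert-butyl(dimethyl)silyl]oxy}-4,6-dimethoxyphenyl)hexan-1-one | CCCCCC(=O)c1c(O[Si](C)(C)C(C)(C)C)cc(OC)cc1OC | intermediate
6 | tert-butyl[2-(hept-1-en-2-yl)-3,5-dimethoxyphenoxy]dimethylsilane | C=C(CCCCC)c1c(O[Si](C)(C)C(C)(C)C)cc(OC)cc1OC | intermediate (not isolated)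
7 | 2-(hept-1-en-2-yl)-3,5-dimethoxyphenol | C=C(CCCCC)c1c(O)cc(OC)cc1OC | intermediate
8 | carbon monoxide | [C-]#[O+] | starting material
9 | (4R)-5,7-dimethoxy-4-pentylchroman-2-one | CCCCC[C@@H]1CC(=O)Oc2cc(OC)cc(OC)c21 | intermediate
10 | tigloyl chloride, (2E)-2-methylbut-2-enoyl chloride | C/C=C(\C)C(Cl)=O | starting material
11 | (4R)-5,7-dimethoxy-8-[(2E)-2-methylbut-2-enoyl]-4-pentylchroman-2-one | CCCCC[C@@H]1CC(=O)Oc2c(C(=O)/C(C)=C/C)c(OC)cc(OC)c21 | intermediate
12 | (4R)-7-hydroxy-5-methoxy-8-[(2E)-2-methylbut-2-enoyl]-4-pentylchroman-2-one | CCCCC[C@@H]1CC(=O)Oc2c(C(=O)/C(C)=C/C)c(O)cc(OC)c21 | intermediate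
13 | (4R,8S,9R)-5-methoxy-8,9-dimethyl-4-pentyl-3,4,8,9-tetrahydro-2H,10H-pyrano[2,3-f]chromene-2,10-dione | CCCCC[C@@H]1CC(=O)Oc2c1c(OC)cc1O[C@@H](C)[C@@H](C)C(=O)c21 | intermediate
14 | (4R,8S,9R)-6-bromo-5-methoxy-8,9-dimethyl-4-pentyl-3,4,8,9-tetrahydro-2H,10H-pyrano[2,3-f]chromene-2,10-dione | CCCCC[C@@H]1CC(=O)Oc2c1c(OC)c(Br)c1O[C@@H](C)[C@@H](C)C(=O)c21 | intermediate
15 | tributyl(3-methylbut-2-enyl)stannane | CCCC[Sn](CCCC)(CCCC)CC=C(C)C | starting material
16 | (4R,8S,9R)-5-methoxy-8,9-dimethyl-6-(3-methylbut-2-en-1-yl)-4-pentyl-3,4,8,9-tetrahydro-2H,10H-pyrano[2,3-f]chromene-2,10-dione | CCCCC[C@@H]1CC(=O)Oc2c1c(OC)c(CC=C(C)C)c1O[C@@H](C)[C@@H](C)C(=O)c21 | intermediate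
17 | (3R)-3-[(2S,3R)-5-hydroxy-7-methoxy-2,3-dimethyl-8-(3-methylbut-2-en-1-yl)-4-oxo-3,4-dihydro-2H-chromen-6-yl]octanoic acid | CCCCC[C@H](CC(=O)O)c1c(O)c2c(c(CC=C(C)C)c1OC)O[C@@H](C)[C@@H](C)C2=O | target

Total step count: 10
Longest linear sequence: 10 steps (1 to 17); compounds 2, 8, 10 and 15 are bought.

Steps most likely to fail

Step 4 (key step). The diphosphine may discriminate poorly between the faces of this hindered alkene, reversible hydropalladation may move the double bond into the pentyl chain, or simple hydrogenation may compete, so that 9 forms with low ee or in low yield. The fallback sets out from ketone 4 and makes the same lactone by asymmetric reduction instead of carbonylation. Heating 4 with ethyl (triphenylphosphoranylidene)acetate in refluxing N,N-diethylaniline (Wittig olefination) should give ethyl (2Z)-3-(2-hydroxy-4,6-dimethoxyphenyl)oct-2-enoate F1, which lactonises in the flask to 5,7-dimethoxy-4-pentyl-2H-chromen-2-one F2. Enantioselective copper hydride conjugate reduction then sets C4, using Cu(OAc)2, the DTBM-SEGPHOS antipode that delivers hydride to the face leading to 4R, diethoxymethylsilane and t-BuOH in toluene. The tandem 1,2-reduction gives the lactol (4R)-5,7-dimethoxy-4-pentylchroman-2-ol F3, and oxidation with TEMPO/PhI(OAc)2 comes back to the route at 9.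

Step 9. Transfer of the bulky prenyl group to palladium at the doubly ortho-substituted C–Br bond may be slow, coupling may occur through the tertiary allylic terminus (reverse prenyl), and long heating may epimerise C3 of the chromanone. The fallback sets out from bromide 14 and builds the prenyl group in two stages. Stille coupling with allyltributylstannane (Pd(PPh3)4, toluene, 90 °C), whose unhindered allyl group transfers faster and allows only one regiochemistry, should give (4R,8S,9R)-5-methoxy-8,9-dimethyl-4-pentyl-6-(prop-2-en-1-yl)-3,4,8,9-tetrahydro-2H,10H-pyrano[2,3-f]chromene-2,10-dione F4. Cross-metathesis with 2-methylbut-2-ene (second-generation Grubbs catalyst, CH2Cl2, 40 °C) then forms the trisubstituted alkene and comes back to the route at 16.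

Step 10. Hydroxide may enolise C3 (cis to trans) or open the chromanone by retro-oxa-Michael elimination before the lactone is cleaved, and acidification may close the lactone again. The fallback sets out from 16 and avoids base altogether. Acid-catalysed ring-opening transesterification with allyl alcohol (camphorsulfonic acid cat., rt) should give prop-2-en-1-yl (3R)-3-[(2S,3R)-5-hydroxy-7-methoxy-2,3-dimethyl-8-(3-methylbut-2-en-1-yl)-4-oxo-3,4-dihydro-2H-chromen-6-yl]octanoate F5. Allyl transfer to phenylsilane under zerovalent palladium catalysis (Pd(PPh3)4, PhSiH3, CH2Cl2, rt) then releases the acid and comes back to the route at 17.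

Further compounds
F1 | step 4 | ethyl (2Z)-3-(2-hydroxy-4,6-dimethoxyphenyl)oct-2-enoate | CCCCC/C(=C/C(=O)OCC)c1c(O)cc(OC)cc1OC
F2 | step 4 | 5,7-dimethoxy-4-pentyl-2H-chromen-2-one | CCCCCC1=CC(=O)Oc2cc(OC)cc(OC)c21
F3 | step 4 | (4R)-5,7-dimethoxy-4-pentylchroman-2-ol | CCCCC[C@@H]1CC(O)Oc2cc(OC)cc(OC)c21
F4 | step 9 | (4R,8S,9R)-5-methoxy-8,9-dimethyl-4-pentyl-6-(prop-2-en-1-yl)-3,4,8,9-tetrahydro-2H,10H-pyrano[2,3-f]chromene-2,10-dione | CCCCC[C@@H]1CC(=O)Oc2c1c(OC)c(CC=C)c1O[C@@H](C)[C@@H](C)C(=O)c21
F5 | step 10 | prop-2-en-1-yl (3R)-3-[(2S,3R)-5-hydroxy-7-methoxy-2,3-dimethyl-8-(3-methylbut-2-en-1-yl)-4-oxo-3,4-dihydro-2H-chromen-6-yl]octanoate | CCCCC[C@H](CC(=O)OCC=C)c1c(O)c2c(c(CC=C(C)C)c1OC)O[C@@H](C)[C@@H](C)C2=O
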